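**Assumptions.** Germacrone (achiral; bulk isolate from zdravetz or zedoary oil) and tert-butyl bis(2,2,2-trifluoroethyl)phosphonoacetate are taken as purchasable. Sesquiterpene numbering is used (eudesmane: C14 on C10, C15 on C4; eremophilane: C14 on C5, C15 on C4; C11–C13 = isopropylidene on C7). β means the face of the C14 methyl group.

## Retrosynthetic overview

1. C3–O ester bond, made last: Mitsunobu esterification with inversion joins the (Z,Z) side-chain acid to the 3β-hydroxy diosphenol; the enol OH stays free.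
2. Eremophilane ⇐ eudesmane: an epoxide-triggered 1,2-H (C5→C4) / 1,2-CH3 (C10→C5) shift cascade of a 3β,4β-epoxy-9-hydroxyeudesmenone sets C4 and C5 and ends in the diosphenol.
3. Eudesmane ⇐ germacrane: the C5–C10 bond is closed by an enantioselective proton-initiated transannular cyclization of achiral germacrone.
4. Side-chain acid ⇐ angelic acid + chloroacetone + a Z-selective Still–Gennari olefination.
5. Ring order: ten-membered carbocycle (bought in germacrone) → trans-decalin by the transannular C5–C10 bond → methyl shift turns the eudesmane into the eremophilane.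

## Route

Step 1
Reactants: 1 germacrone
Product: 3 (5R,10R)-eudesma-3,7(11)-dien-8-one, via eudesman-4-yl cation 2 (not isolated)
Conditions: IDPi TfNH–P(O2R*)=N–P(O2R*)=NTf (O2R* = 3,3'-Ar2-1,1'-binaphthalene-2,2'-diolate, Ar = 3,5-(CF3)2C6H3, Tf = SO2CF3; 5 mol %; the enantiomer that gives the (5R,10R) product in the screen), (CF3)3COH, 0 °C to rt; AgNO3–silica chromatography
Reagents that add atoms: none
Why: Proposed new method: the confined chiral acid protonates C1 of one of the two planar-chiral conformers of achiral 1 that interconvert at room temperature (Curtin–Hammett selection), C5 of the 4,5-alkene attacks C10 across the ring through the chair–chair conformer to give trans-fused cation 2 (5α-H, 10β-CH3, setting C5 and C10), and the counter-anion removes H3 (E1) to give the endocyclic 3-ene, copying germacrene A → eudesmyl cation; the closest known reactions are the acid-catalysed transannular cyclization of germacrone to racemic selinadienones and IDPi-catalysed enantioselective proton-initiated olefin and polyene cyclizations.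

Step 2
Reactants: 3 (5R,10R)-eudesma-3,7(11)-dien-8-one
Product: 5 3β,4β-epoxyeudesm-7(11)-en-8-one, via bromohydrin 4 (not isolated)
Conditions: NBS, THF/H2O 4:1, 0 °C; then K2CO3, MeOH, 0 °C to rt
Reagents that add atoms: water, O
Why: Bromohydrin formation and Williamson-type closure: Br+ adds to the less hindered α face of the 3-ene, water opens the bromonium ion at tertiary C4 from the β face (Markovnikov, trans-diaxial, Fürst–Plattner) and the 4β-alkoxide displaces the 3α-bromide with inversion, giving the β-epoxide that a peracid does not give and whose C4–O bond is anti-periplanar to H5α.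

Step 3
Reactants: 5 3β,4β-epoxyeudesm-7(11)-en-8-one
Product: 7 3β,4β-epoxy-9α-hydroxyeudesm-7(11)-en-8-one, via potassium enolate 6 (not isolated)
Conditions: KN(SiMe3)2, THF, −78 °C; 2-(phenylsulfonyl)-3-phenyloxaziridine, −78 °C; aq NH4Cl
Reagents that add atoms: 2-(phenylsulfonyl)-3-phenyloxaziridine (Davis oxaziridine), O=S(=O)(N1OC1c1ccccc1)c1ccccc1
Why: Kinetic α'-deprotonation of the enone at C9 (the only α-CH2) followed by Davis enolate hydroxylation anti to the axial 10β-CH3 gives the 9α-ketol without touching the epoxide; the C9 configuration is erased again in step 4.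

Step 4
Reactants: 7 3β,4β-epoxy-9α-hydroxyeudesm-7(11)-en-8-one
Product: 10 (3S,4R,5R)-3,9-dihydroxyeremophila-7(11),9-dien-8-one, via C5 carbocation 8 (not isolated), via C10 carbocation 9 (not isolated)
Conditions: BF3·OEt2 (0.5 equiv), CH2Cl2, −78 to 0 °C; aq NaHCO3
Reagents that add atoms: none
Why: Proposed new method: cleavage of the BF3-activated tertiary C4–O bond is assisted by the anti-periplanar axial H5α, whose 1,2-shift sets C4 (4β-CH3) and gives 8, the now anti-periplanar axial 10β-CH3 then migrates to C5 (setting the quaternary centre and relieving the 4β/10β syn-diaxial methyl strain) to give 9, and loss of H9 ends the cascade in the conjugated hydrogen-bonded diosphenol, copying eudesmyl cation → eremophilane in aristolochene biosynthesis; the closest known reactions are the Westphalen and backbone rearrangements of 5α,6α- and 4α,5α-epoxy steroids and the acid-induced methyl shift of 4α,5α-epoxyeudesmanes to eremophilanes.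

Step 5
Reactants: 11 angelic acid [(2Z)-2-methylbut-2-enoic acid], 12 chloroacetone
Product: 14 2-oxopropyl (2Z)-2-methylbut-2-enoate, via potassium angelate 13 (not isolated)
Conditions: K2CO3, KI (cat.), DMF, rt
Reagents that add atoms: none
Why: SN2 O-alkylation of the carboxylate by the α-chloroketone never activates the acyl carbon, so the Z (angelate) geometry is kept.

Step 6
Reactants: 14 2-oxopropyl (2Z)-2-methylbut-2-enoate, 15 tert-butyl bis(2,2,2-trifluoroethyl)phosphonoacetate
Product: 17 tert-butyl (2Z)-3-methyl-4-{[(2Z)-2-methylbut-2-enoyl]oxy}but-2-enoate, via phosphonate carbanion 16 (not isolated)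
Conditions: 15, KN(SiMe3)2, 18-crown-6, THF, −78 °C; then 14, −78 °C; chromatography
Reagents that add atoms: none
Why: Still–Gennari variant of the Horner–Wadsworth–Emmons olefination: the electron-poor phosphonate with a dissociated potassium ion eliminates fast from the kinetic adduct and places CO2tBu cis to the CH2O-bearing substituent (Z), as known for α-oxygenated ketones in butenolide syntheses; the minor E isomer is removed by chromatography.

Step 7
Reactants: 17 tert-butyl (2Z)-3-methyl-4-{[(2Z)-2-methylbut-2-enoyl]oxy}but-2-enoate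
Product: 18 (2Z)-3-methyl-4-{[(2Z)-2-methylbut-2-enoyl]oxy}but-2-enoic acid
Conditions: CF3CO2H/CH2Cl2 1:4, 0 °C; used at once
Reagents that add atoms: none
Why: Acidolysis of the tert-butyl ester (E1 loss of isobutene) leaves the allylic angelate and both Z double bonds intact at 0 °C.

Step 8
Reactants: 10 (3S,4R,5R)-3,9-dihydroxyeremophila-7(11),9-dien-8-one, 18 (2Z)-3-methyl-4-{[(2Z)-2-methylbut-2-enoyl]oxy}but-2-enoic acid
Product: 20 (3R,4R,5R)-9-hydroxy-8-oxoeremophila-7(11),9-dien-3-yl (2Z)-3-methyl-4-{[(2Z)-2-methylbut-2-enoyl]oxy}but-2-enoate, via alkoxyphosphonium carboxylate 19 (not isolated)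
Conditions: PPh3, DIAD, 18 (2 equiv), toluene, 0 °C to rt
Reagents that add atoms: none
Why: Mitsunobu esterification: only the aliphatic 3β-OH is activated as 19 (the hydrogen-bonded enol OH is not displaced and the acid is never activated, so neither enol acylation nor Z/E scrambling occurs) and the carboxylate attacks C3 from the α face with SN2 inversion, turning the axial 3β-OH into the equatorial 3α-ester (3R) of the target.

## Compound list

1 | germacrone, (3E,7E)-3,7-dimethyl-10-(propan-2-ylidene)cyclodeca-3,7-dien-1-one | C/C1=C\CC/C(C)=C/CC(=C(C)C)C(=O)C1 | starting material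
2 | 8-oxoeudesm-7(11)-en-4-yl cation, trans-fused (5α-H, 10β-CH3), ion pair with the catalyst anion | C[C+]1CCC[C@]2(C)CC(=O)C(=C(C)C)C[C@@H]12 | intermediate
3 | (5R,10R)-eudesma-3,7(11)-dien-8-one (5α-H, 10β-CH3) | CC1=CCC[C@]2(C)CC(=O)C(=C(C)C)C[C@@H]12 | intermediate
4 | 3α-bromo-4β-hydroxyeudesm-7(11)-en-8-one (5α-H, 10β-CH3; Br and OH trans-diaxial) | C[C@]1(O)[C@H](Br)CC[C@]2(C)CC(=O)C(=C(C)C)C[C@@H]12 | intermediate
5 | 3β,4β-epoxyeudesm-7(11)-en-8-one (5α-H, 10β-CH3) | C[C@]12O[C@H]1CC[C@]3(C)CC(=O)C(=C(C)C)C[C@@H]23 | intermediate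
6 | potassium 8-enolate (C8–O−, C8=C9) of 5 | C[C@]12O[C@H]1CC[C@]3(C)C=C([O-])C(=C(C)C)C[C@@H]23.[K+] | intermediate
7 | 3β,4β-epoxy-9α-hydroxyeudesm-7(11)-en-8-one (5α-H, 10β-CH3) | C[C@]12O[C@H]1CC[C@]3(C)[C@H](O)C(=O)C(=C(C)C)C[C@@H]23 | intermediate
8 | C5 carbocation: 9α-hydroxy-8-oxoeudesm-7(11)-ene with 3β-OBF3−, 4α-H/4β-CH3, 10β-CH3, positive charge on C5 (zwitterion) | C[C@H]1[C@@H](O[B-](F)(F)F)CC[C@]2(C)[C@H](O)C(=O)C(=C(C)C)C[C+]12 | intermediate
9 | C10 carbocation: 9α-hydroxy-8-oxoeremophil-7(11)-ene with 3β-OBF3−, 4β-CH3, 5β-CH3, positive charge on C10 (zwitterion) | C[C@H]1[C@@H](O[B-](F)(F)F)CC[C+]2[C@H](O)C(=O)C(=C(C)C)C[C@]12C | intermediate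
10 | (3S,4R,5R)-3,9-dihydroxyeremophila-7(11),9-dien-8-one (3β-OH, cis to both β-methyls) | O[C@H]1CCC2=C(O)C(=O)C(=C(C)C)C[C@]2(C)[C@H]1C | intermediate
11 | angelic acid, (2Z)-2-methylbut-2-enoic acid | C/C=C(/C)C(=O)O | starting material
12 | chloroacetone | CC(=O)CCl | starting material
13 | potassium (2Z)-2-methylbut-2-enoate | C/C=C(/C)C(=O)[O-].[K+] | intermediate
14 | 2-oxopropyl (2Z)-2-methylbut-2-enoate | C/C=C(/C)C(=O)OCC(C)=O | intermediate
15 | tert-butyl 2-[bis(2,2,2-trifluoroethoxy)phosphoryl]acetate | CC(C)(C)OC(=O)CP(=O)(OCC(F)(F)F)OCC(F)(F)F | starting material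
16 | potassium salt of the α-carbanion of 15 | CC(C)(C)OC(=O)[CH-]P(=O)(OCC(F)(F)F)OCC(F)(F)F.[K+] | intermediate
17 | tert-butyl (2Z)-3-methyl-4-{[(2Z)-2-methylbut-2-enoyl]oxy}but-2-enoate | C/C=C(/C)C(=O)OC/C(C)=C\C(=O)OC(C)(C)C | intermediate
18 | (2Z)-3-methyl-4-{[(2Z)-2-methylbut-2-enoyl]oxy}but-2-enoic acid | C/C=C(/C)C(=O)OC/C(C)=C\C(=O)O | intermediate
19 | 3β-(triphenylphosphoniooxy) derivative of 10, as its salt with the carboxylate of 18 | c1ccccc1[P+](c1ccccc1)(c1ccccc1)O[C@H]1CCC2=C(O)C(=O)C(=C(C)C)C[C@]2(C)[C@H]1C.C/C=C(/C)C(=O)OC/C(C)=C\C(=O)[O-] | intermediate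
20 | (3R,4R,5R)-9-hydroxy-8-oxoeremophila-7(11),9-dien-3-yl (2Z)-3-methyl-4-{[(2Z)-2-methylbut-2-enoyl]oxy}but-2-enoate (CNP0228871.1) | C/C=C(/C)C(=O)OC/C(C)=C\C(=O)O[C@@H]1CCC2=C(O)C(=O)C(=C(C)C)C[C@]2(C)[C@H]1C | target

## Step count and risks

Total: 8 steps. Longest linear sequence: 5 steps (1 → 3 → 5 → 7 → 10 → 20); the side chain takes 3 steps (5–7) before the coupling.

**Step 1** (enantioselectivity and the 3-ene / 4(15)-ene ratio are unproven). Fallback from 1 back to 3, with reagent-controlled epoxidation in place of asymmetric protonation. Shi epoxidation of 1 (1,2:4,5-di-O-isopropylidene-β-D-erythro-2,3-hexodiulo-2,6-pyranose, KHSO5, K2CO3 buffer, MeCN/dimethoxymethane/H2O, 0 °C) and separation from the 4,5-epoxide gives (1R,10R)-1,10-epoxygermacra-4,7(11)-dien-8-one F1. BF3·OEt2 in CH2Cl2 at −78 °C opens the epoxide at C10 with anti attack of C5 (epoxide-initiated transannular cyclization) to give 1β-hydroxyeudesma-3,7(11)-dien-8-one F2. KN(SiMe3)2/CS2/MeI gives the S-methyl xanthate F3, and Bu3SnH with azobisisobutyronitrile in toluene at 90 °C (Barton–McCombie) removes the C1 oxygen and returns 3.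

**Step 4** (competing 3-ketone formation by hydride shift from C3, fluorohydrin or 4(15)-ene and 5-ene formation, and interference by the ketol).

**Step 8** (Mitsunobu at a hindered axial alcohol: elimination to the 2- or 3-ene, or retention through an acyloxyphosphonium). Fallback from 10 to 20, with the inversion separated from the acylation. Mitsunobu reaction with the stronger, smaller 4-nitrobenzoic acid gives the 3α-(4-nitrobenzoate) F4. K2CO3/MeOH frees (3R,4R,5R)-3,9-dihydroxyeremophila-7(11),9-dien-8-one F5. Acylation of both hydroxyls with 18 (2.5 equiv, 1-ethyl-3-(3-dimethylaminopropyl)carbodiimide hydrochloride, 4-(dimethylamino)pyridine) gives the 3,9-bis-ester F6. Brief K2CO3 (cat.)/MeOH at 0 °C cleaves only the activated enol ester and gives 20.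

## Further compounds

F1 | step 1 | (1R,10R)-1,10-epoxygermacra-4,7(11)-dien-8-one | C/C1=C\CC(=C(C)C)C(=O)C[C@@]2(C)O[C@@H]2CC1
F2 | step 1 | 1β-hydroxyeudesma-3,7(11)-dien-8-one (5α-H, 10β-CH3) | CC1=CC[C@@H](O)[C@]2(C)CC(=O)C(=C(C)C)C[C@@H]12
F3 | step 1 | O-[8-oxoeudesma-3,7(11)-dien-1β-yl] S-methyl carbonodithioate | CC1=CC[C@@H](OC(=S)SC)[C@]2(C)CC(=O)C(=C(C)C)C[C@@H]12
F4 | step 8 | (3R,4R,5R)-9-hydroxy-8-oxoeremophila-7(11),9-dien-3-yl 4-nitrobenzoate | O=C(O[C@@H]1CCC2=C(O)C(=O)C(=C(C)C)C[C@]2(C)[C@H]1C)c1ccc(cc1)[N+](=O)[O-]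
F5 | step 8 | (3R,4R,5R)-3,9-dihydroxyeremophila-7(11),9-dien-8-one | O[C@@H]1CCC2=C(O)C(=O)C(=C(C)C)C[C@]2(C)[C@H]1C
F6 | step 8 | 3,9-bis-ester of F5 with acid 18 | C/C=C(/C)C(=O)OC/C(C)=C\C(=O)O[C@@H]1CCC2=C(OC(=O)/C=C(C)\COC(=O)/C(C)=C\C)C(=O)C(=C(C)C)C[C@]2(C)[C@H]1C
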